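**Retrosynthetic overview**
- The (E)-bromovinyl group comes from a C2 carbaldehyde (Takai–Utimoto olefination), which comes from a C2 methyl ester (DIBAL-H); the alkene is carried through ring formation at the carboxyl oxidation level.
- The oxolane, the only ring, is formed in one step by a three-component carbonyl-ylide [3+2] cycloaddition that makes C4–C5 and C2–C3: (R)-2-bromo-3-chloro-2-methylpropanal (C5 and the side chain) + methyl 2-diazopropanoate (C2 with its CH3 and CO2Me) + vinyl bromide (C4H2–C3HBr).
- Enabling feature: ring oxygen O1 lies between C5 (a CH, i.e. an aldehyde carbon) and C2 (a quaternary carbon that can carry an ester), so C5–O1–C2 is a masked carbonyl ylide; the C3(H)(Br)–C4H2 edge opposite O1 is vinyl bromide with the ring bromine already in place.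
- The C–Br stereocentre of the side chain is made first (enantioselective bromochlorination of methallyl alcohol, then oxidation) and is the only source of absolute configuration; it steers C5, and ylide geometry and endo approach relay this to C2 and C3.

Key step: step 4

Remark: oxolane numbering is used throughout (O1, C2 quaternary, C3 CHBr, C4 CH2, C5 CH). The target is (2S,3R,5R) with a (2R) side chain; side chain, C2–CH3 and C3–Br are on one face and the bromovinyl group on the other. The ligand enantiomer in step 1 is assumed to be the one that delivers the (R)-bromochloride.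

**Step 1**
Reactants: 1 2-methylprop-2-en-1-ol (methallyl alcohol)
Product: 2 (2R)-2-bromo-3-chloro-2-methylpropan-1-ol
Conditions: NBS, ClTi(OiPr)3, chiral tridentate Schiff-base ligand (cat.), hexanes, −20 °C
Reagents that add atoms: N-bromosuccinimide, O=C1CCC(=O)N1Br; chlorotitanium triisopropoxide, CC(C)O[Ti](Cl)(OC(C)C)OC(C)C
Why: Proposed new method: with 1 held on the chiral Ti(IV)–Schiff-base complex, NBS should deliver Br+ to the alkene face chosen by the ligand while chloride is passed from titanium to the distal carbon in an anti addition, so that Br ends on C2 (the new quaternary stereocentre) and Cl on C3; the closest known reaction type is the Ti(IV)/Schiff-base-catalysed enantioselective bromochlorination of 3-substituted allylic alcohols (Br at C2, Cl at C3), which here has to override the Markovnikov bias of a 2-substituted allylic alcohol.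

**Step 2**
Reactants: 2 (2R)-2-bromo-3-chloro-2-methylpropan-1-ol
Product: 3 (2R)-2-bromo-3-chloro-2-methylpropanal
Conditions: Dess–Martin periodinane, CH2Cl2, 0 °C to rt
Reagents that add atoms: none
Why: Dess–Martin oxidation should stop at the aldehyde under neutral conditions, the stereocentre being quaternary (no α-H, so no epimerisation or enol-driven loss of chloride) and the alkyl halides inert.

**Step 3**
Reactants: 4 methyl 2-methyl-3-oxobutanoate
Product: 5 methyl 2-diazopropanoate
Conditions: p-ABSA, DBU, MeCN, 0 °C to rt
Reagents that add atoms: 4-acetamidobenzenesulfonyl azide, CC(=O)Nc1ccc(cc1)S(=O)(=O)N=[N+]=[N-]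
Why: Regitz deacylative diazo transfer: the enolate of the 2-substituted acetoacetate takes up the azide terminus and the acetyl group is expelled onto the sulfonamide nitrogen, leaving the α-alkyl-α-diazo ester.

**Step 4**
Reactants: 3 (2R)-2-bromo-3-chloro-2-methylpropanal; 5 methyl 2-diazopropanoate; 6 bromoethene (vinyl bromide)
Product: 8 methyl (2S,3R,5R)-3-bromo-5-[(2R)-2-bromo-1-chloropropan-2-yl]-2-methyloxolane-2-carboxylate, via carbonyl ylide 7 (not isolated)
Conditions: Rh2(OPiv)4 (cat.), excess vinyl bromide/CH2Cl2, −78 °C, slow addition of 5
Reagents that add atoms: none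
Why: Proposed new method: Rh2(OPiv)4 should release N2 from 5 and pass the carbene carbon to the carbonyl oxygen of 3 (lone pair anti to the quaternary α-carbon) to give the E-oxocarbenium/ester-enolate ylide 7, which adds across vinyl bromide in a concerted but asynchronous [π4s+π2s] 1,3-dipolar cycloaddition; the closest known reaction type is the Rh(II) pivalate, −78 °C three-component coupling of aldehydes, α-alkyl-α-diazoesters and alkene or alkyne dipolarophiles, not yet shown with a vinyl halide or an α-halo aliphatic aldehyde. The oxolane is closed by this intermolecular [3+2] cycloaddition, the dipole supplying C5–O1–C2 and the dipolarophile C3–C4, with both σ-bonds (C4–C5 and C2–C3) formed suprafacially in the same event. The regiochemistry needed (CH2 to C5, CHBr to C2) follows from polarity matching: the nucleophilic CH2 terminus of vinyl bromide bonds to the oxocarbenium carbon and the bromine-stabilised α-carbon is captured by the ester-bearing carbanion carbon, the pairing that both frontier-orbital interactions favour. C5 is set by the (R)-C–Br stereocentre of 3 (Felkin–Anh: C–Br anti to the incoming CH2, which passes CH3 and not CH2Cl); C2 is set by the ylide geometry (side chain outward at C5; at C2 the CO2Me inward in the s-cis, enol-ether-like arrangement held by a C5–H···O=C contact, CH3 outward), which places CH3 cis to the side chain; C3 is set by endo approach of Br under the ylide oxygen, the exo quadrant being blocked by the inward ester, which places Br cis to CH3. Chemoselectivity (ylide formation over β-hydride shift to methyl acrylate, cyclopropanation of 6, epoxide closure or dioxolane formation with a second aldehyde) should be secured by the pivalate catalyst at −78 °C, slow addition of 5, the hindered α-quaternary aldehyde and the large excess of 6. Because all three ring centres are relayed from one stereocentre, any leakage should give separable diastereomers and not the enantiomer.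

**Step 5**
Reactants: 8 methyl (2S,3R,5R)-3-bromo-5-[(2R)-2-bromo-1-chloropropan-2-yl]-2-methyloxolane-2-carboxylate
Product: 10 (2S,3R,5R)-3-bromo-5-[(2R)-2-bromo-1-chloropropan-2-yl]-2-methyloxolane-2-carbaldehyde, via aluminium hemiacetal 9 (not isolated)
Conditions: DIBAL-H, CH2Cl2, −78 °C; then MeOH, aq. Rochelle salt
Reagents that add atoms: none
Why: DIBAL-H half-reduction of an ester: one hydride adds at −78 °C and the α-alkoxy-chelated aluminium hemiacetal 9 should not collapse until work-up, so over-reduction is held back, while the carbonyl carbon sits on a quaternary centre (no epimerisation, no enolate-driven loss of the C3 bromide) and alkyl halides are inert to DIBAL-H at this temperature.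

**Step 6**
Reactants: 10 (2S,3R,5R)-3-bromo-5-[(2R)-2-bromo-1-chloropropan-2-yl]-2-methyloxolane-2-carbaldehyde
Product: 11 (2S,3R,5R)-3-bromo-5-[(2R)-2-bromo-1-chloropropan-2-yl]-2-[(E)-2-bromoethenyl]-2-methyloxolane
Conditions: CrCl2, CHBr3, THF, 0 °C to rt
Reagents that add atoms: bromoform, BrC(Br)Br
Why: Takai–Utimoto olefination: the gem-dichromium species from CHBr3 and CrCl2 should add to the aldehyde and eliminate to the (E)-bromoalkene selectively, the adjacent quaternary stereocentre being non-epimerisable and unactivated alkyl halides reacting only slowly with Cr(II) at this temperature.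

**Compound list**
1 | 2-methylprop-2-en-1-ol | CC(=C)CO | starting material
2 | (2R)-2-bromo-3-chloro-2-methylpropan-1-ol | C[C@](Br)(CCl)CO | intermediate
3 | (2R)-2-bromo-3-chloro-2-methylpropanal | C[C@](Br)(CCl)C=O | intermediate
4 | methyl 2-methyl-3-oxobutanoate | COC(=O)C(C)C(C)=O | starting material
5 | methyl 2-diazopropanoate | COC(=O)C(C)=[N+]=[N-] | intermediate
6 | bromoethene (vinyl bromide) | C=CBr | starting material
7 | carbonyl ylide, [(1E,2R)-2-bromo-3-chloro-2-methylpropylidene](1-methoxy-1-oxopropan-2-id-2-yl)oxonium (CO2Me inward, CH3 outward) | C[C@](Br)(CCl)/C=[O+]/[C-](C)C(=O)OC | intermediate (not isolated)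
8 | methyl (2S,3R,5R)-3-bromo-5-[(2R)-2-bromo-1-chloropropan-2-yl]-2-methyloxolane-2-carboxylate | C[C@](Br)(CCl)[C@H]1C[C@@H](Br)[C@](C)(C(=O)OC)O1 | intermediate
9 | diisobutylaluminium methyl hemiacetal of 10 (hemiacetal carbon undefined) | C[C@](Br)(CCl)[C@H]1C[C@@H](Br)[C@](C)(C(OC)O[Al](CC(C)C)CC(C)C)O1 | intermediate (not isolated)
10 | (2S,3R,5R)-3-bromo-5-[(2R)-2-bromo-1-chloropropan-2-yl]-2-methyloxolane-2-carbaldehyde | C[C@](Br)(CCl)[C@H]1C[C@@H](Br)[C@](C)(C=O)O1 | intermediate
11 | (2S,3R,5R)-3-bromo-5-[(2R)-2-bromo-1-chloropropan-2-yl]-2-[(E)-2-bromoethenyl]-2-methyloxolane | C[C@](Br)(CCl)[C@H]1C[C@@H](Br)[C@](C)(/C=C/Br)O1 | target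

**Totals**
Total step count: 6. Longest linear sequence: 5 steps (steps 1, 2, 4, 5, 6); step 3 is a one-step branch.

**Steps most likely to fail**

1. Step 4 (Proposed new method). What may go wrong: the ylide may react through the other rotamer (ester outward), which would put the side chain cis to the ester; facial discrimination by the side-chain stereocentre may be weak, since only CH3 versus CH2Cl is distinguished; the ylide may close to the epoxide or be taken up by a second aldehyde before the weak dipolarophile reacts. Fallback, known chemistry, from 3 back to 11, building the ring by haloetherification instead of cycloaddition. A vinylogous Mukaiyama aldol of 3 with the silyl ketene acetal of methyl tiglate (BF3·OEt2, CH2Cl2, −78 °C; Felkin–Anh control by the C–Br centre) would give methyl (2E,5R,6R)-6-bromo-7-chloro-5-hydroxy-2,6-dimethylhept-2-enoate F1. Reduction with excess DIBAL-H would give (2E,5R,6R)-6-bromo-7-chloro-2,6-dimethylhept-2-ene-1,5-diol F2, and MnO2 would oxidise only the allylic alcohol to (2E,5R,6R)-6-bromo-7-chloro-5-hydroxy-2,6-dimethylhept-2-enal F3. Takai–Utimoto olefination would give (1E,3E,6R,7R)-1,7-dibromo-8-chloro-3,7-dimethylocta-1,3-dien-6-ol F4. 5-Endo bromoetherification of F4 with 2,4,4,6-tetrabromocyclohexa-2,5-dienone (CH2Cl2) should attack the more electron-rich trisubstituted alkene; anti addition of O and Br across the E-alkene places Br cis to CH3. The C2/C5 relationship is not secured in this closure, so 11 would have to be separated from its 2,5-diastereomer.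

2. Step 1 (Proposed new method). What may go wrong: chloride may open the activated alkene at the tertiary carbon (Markovnikov sense) and give the constitutional isomer, or facial discrimination on a 2-substituted allylic alcohol may be poor. Fallback, known chemistry, from 1 back to 3, replacing asymmetric catalysis by a resolution. Oxidation of 1 with activated MnO2 would give 2-methylprop-2-enal F5. Conjugate addition of dry HCl would give 3-chloro-2-methylpropanal F6. Acid-catalysed α-bromination (Br2, CH2Cl2) would give racemic 2-bromo-3-chloro-2-methylpropanal F7. Acetalisation with (1R,2R)-hydrobenzoin (cat. TsOH, benzene, water removal) would give two dioxolanes that differ only at the C–Br centre and should be separable by crystallisation or chromatography, the configuration being assigned by X-ray: (4R,5R)-2-[(2R)-2-bromo-1-chloropropan-2-yl]-4,5-diphenyl-1,3-dioxolane F8 is kept and (4R,5R)-2-[(2S)-2-bromo-1-chloropropan-2-yl]-4,5-diphenyl-1,3-dioxolane F9 is set aside. Acid hydrolysis of F8 (aq. TFA) returns to 3.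

3. Step 6. What may go wrong: single-electron reduction of the tertiary bromide by Cr(II) followed by loss of the vicinal chloride (reductive elimination to an isopropenyl group), halogen exchange at the new vinyl position, or slow addition to the hindered aldehyde. Fallback from 10 back to 11 through an alkyne. Seyferth–Gilbert homologation with the Ohira–Bestmann reagent (K2CO3, MeOH) would give (2S,3R,5R)-3-bromo-5-[(2R)-2-bromo-1-chloropropan-2-yl]-2-ethynyl-2-methyloxolane F10. Hydrozirconation with Cp2Zr(H)Cl (THF), then bromination of the (E)-alkenylzirconium with NBS, should give 11 with the E geometry fixed by syn addition and retentive bromination.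

**Further compounds**
F1 | step 4 | methyl (2E,5R,6R)-6-bromo-7-chloro-5-hydroxy-2,6-dimethylhept-2-enoate | C[C@](Br)(CCl)[C@H](O)C/C=C(\C)C(=O)OC
F2 | step 4 | (2E,5R,6R)-6-bromo-7-chloro-2,6-dimethylhept-2-ene-1,5-diol | C[C@](Br)(CCl)[C@H](O)C/C=C(\C)CO
F3 | step 4 | (2E,5R,6R)-6-bromo-7-chloro-5-hydroxy-2,6-dimethylhept-2-enal | C[C@](Br)(CCl)[C@H](O)C/C=C(\C)C=O
F4 | step 4 | (1E,3E,6R,7R)-1,7-dibromo-8-chloro-3,7-dimethylocta-1,3-dien-6-ol | C[C@](Br)(CCl)[C@H](O)C/C=C(\C)/C=C/Br
F5 | step 1 | 2-methylprop-2-enal | CC(=C)C=O
F6 | step 1 | 3-chloro-2-methylpropanal (racemic) | CC(CCl)C=O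
F7 | step 1 | 2-bromo-3-chloro-2-methylpropanal (racemic) | CC(Br)(CCl)C=O
F8 | step 1 | (4R,5R)-2-[(2R)-2-bromo-1-chloropropan-2-yl]-4,5-diphenyl-1,3-dioxolane | C[C@](Br)(CCl)C1O[C@H](c2ccccc2)[C@@H](c2ccccc2)O1
F9 | step 1 | (4R,5R)-2-[(2S)-2-bromo-1-chloropropan-2-yl]-4,5-diphenyl-1,3-dioxolane | C[C@@](Br)(CCl)C1O[C@H](c2ccccc2)[C@@H](c2ccccc2)O1
F10 | step 6 | (2S,3R,5R)-3-bromo-5-[(2R)-2-bromo-1-chloropropan-2-yl]-2-ethynyl-2-methyloxolane | C[C@](Br)(CCl)[C@H]1C[C@@H](Br)[C@](C)(C#C)O1
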